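(The earlier runs and the new flask are simulated for an exercise.)

Every unit of reagent spent puts one by-product into the flask and every side product takes one out, so c(by-product) plus c(side product) equals the reagent spent.

| flask | starting material | reagent | remark | time |
|---|---|---|---|---|
| green | 0.020 M (in portions, 3) | 0.16 equiv | run made earlier; portions every 2.5 min |  |
| violet | 0.020 M (in portions, 3) | 4 equiv | run made earlier; portions every 2.5 min |  |
| elm | 0.020 M (in portions, 3) | 0.120 equiv | the portions of starting material follow each other after 2.5 min, the first at the start | 80 min |
| maple | 0.020 M (in portions, 3) | 0.400 equiv | the portions of starting material follow each other after 2.5 min, the first at the start | 80 min |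
| larch | 0.020 M (in portions, 3) | 1.20 equiv | the portions of starting material follow each other after 2.5 min, the first at the start | 80 min |
| birch | 0.020 M (in portions, 3) | 3.00 equiv | the portions of starting material follow each other after 2.5 min, the first at the start | 80 min |

| run | time / min | mono adduct / % | double product / % |
|---|---|---|---|
| green | 8.00 | 4 | 0 |
| green | 15.0 | 12 | 0 |
| green | 25.0 | 12 | 2 |
| green | 30.0 | 12 | 0 |
| green | 40.0 | 11 | 2 |
| violet | 8.00 | 30 | 60 |
| violet | 15.0 | 8 | 84 |
| violet | 25.0 | 4 | 87 |
| violet | 30.0 | 0 | 88 |
| violet | 40.0 | 1 | 89 |

(scatter of a reading: 1.5 percentage points)

- share of mono adduct in all that became mono adduct or double product or side product for elm, maple, larch, birch, in this order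
- how that number moves from the first to the last of them (falls, then rises / rises, then falls / rises all the way / hardly changes / falls all the way)

So the by-product, made with the mono adduct, stays in the flask beside it. Green shows what that does. Its mono adduct reads 12 % after 15.0 min and no longer rises, so I took its reagent charge as by-product, 0.00320 M, and the mono adduct as decaying by a pseudo-first-order step in that level. From 12 % to 11 % at 40.0 min, I read a drain constant, the first-order decay rate of the mono adduct per unit of c(by-product), 1.09 M⁻¹ min⁻¹. But that drop is 1 percentage point against a scatter of 1.5 points per reading, so the constant is rough. Violet supports a real drain: at 40.0 min, 10.0 % is missing, which I read as side product.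

For elm, c(by-product) comes to 0.00240 M, so the time constant is 383 min, longer than the run. Green's double product reads 2 % at 40.0 min beside 11 % mono adduct, more than the drop the drain was read from, so it belongs in the elm share; but I reckoned no constant for it, so my elm figure, the surviving mono adduct, 81.2 %, covers the drain and counts no double product. Side product removes by-product, however, so I replaced the falling curve by its mean; that moved my figure to 82.8 %, a small error beside the constant's scatter.

The forecast gave 85 %, 60 %, 20 % and 0.3 %, falls all the way, with “little by-product, so only slow leakage” for elm.

The simulation gave 78.3 %, 48.0 %, 11.6 % and 0 %; the share falls all the way, and my elm figure stood above its value.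

    reagent + mono adduct → double product + by-product (k = 0.0760 M⁻¹ s⁻¹)
    starting material + reagent → other mono adduct + by-product (k = 0.00550 M⁻¹ s⁻¹)
    reagent + other mono adduct → double product + by-product (k = 0.130 M⁻¹ s⁻¹)
    starting material + reagent → mono adduct + by-product (k = 0.140 M⁻¹ s⁻¹)
    mono adduct + by-product → side product (k = 0.0230 M⁻¹ s⁻¹)

In elm, reagent stood at 0.198 % of its charge after 40.0 min, and from then to 80 min double product stayed at 0.410 % while side product rose from 0.940 % to 2.02 % and mono adduct fell from 9.81 % to 8.75 %, where the drain constant on the mean by-product gives 8.95 %. In maple, with reagent at 0.451 % after 40.0 min, the same constant on a mean by-product of 0.00588 M gives 17.7 % from 22.8 %, and the mono adduct stood at 16.6 % at 80 min.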